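**Retrosynthetic overview**

- Target 21 ← diol 20 ← silyl ether 19 ← oxolane ester 18, by debenzylation, desilylation and ester reduction; the skeleton is unchanged.
- 18 ← diazo ester 17. In the oxolane ring (O1, C2–C5), C2 is a benzylic C–H carbon bonded to O1 and its neighbour C3 carries the ester-level carbon C9. The C2–C3 bond is therefore cut back to a rhodium carbene at C3 and the C2–H bond of a bis-benzylic ether; this insertion closes the only ring, last.
- 17 ← ester 14 (deacylative diazo transfer) ← aldol 11, by O-arylmethylation with imidate 5 (the O1–C2 bond), LiBH4 removal of the auxiliary (C9') and silylation.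
- 11 ← imide 9 + aldehyde 3 by Evans syn-aldol (C4–C5 bond, both centres); 3 and 5 come from syringaldehyde 1, 9 from succinate 6 and oxazolidinone 7.

Key step: step 10

Remark: the oxolane is numbered O1, C2 (its aryl cis to the C3 arm C9), C3, C4 (arm C9'), C5; Ar stands for 4-(benzyloxy)-3,5-dimethoxyphenyl; the route is written for whichever antipode of the PTTL catalyst is the matched one for 17.

**Route**

Step 1
Reactants: 1 syringaldehyde; 2 benzyl bromide
Product: 3 4-(benzyloxy)-3,5-dimethoxybenzaldehyde (ArCHO)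
Conditions: K2CO3, DMF, 60 °C
Reagents that add atoms: none
Why: Williamson ether synthesis, in which the phenoxide formed by K2CO3 displaces bromide from 2 while the aldehyde stays inert.

Step 2
Reactants: 3 4-(benzyloxy)-3,5-dimethoxybenzaldehyde
Product: 4 [4-(benzyloxy)-3,5-dimethoxyphenyl]methanol (ArCH2OH)
Conditions: NaBH4, MeOH–THF, 0 °C
Reagents that add atoms: none
Why: borohydride reduction of an aryl aldehyde to the benzylic alcohol, with the ethers untouched.

Step 3
Reactants: 4 [4-(benzyloxy)-3,5-dimethoxyphenyl]methanol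
Product: 5 [4-(benzyloxy)-3,5-dimethoxyphenyl]methyl 2,2,2-trichloroacetimidate
Conditions: Cl3CCN, DBU (10 mol %), CH2Cl2, 0 °C
Reagents that add atoms: trichloroacetonitrile, N#CC(Cl)(Cl)Cl
Why: base-catalysed addition of the benzylic alkoxide to the nitrile (trichloroacetimidate formation), the product being used fresh because electron-rich benzylic imidates rearrange on standing.

Step 4
Reactants: 6 mono-tert-butyl succinate; 7 (R)-4-benzyl-2-oxazolidinone
Product: 9 tert-butyl 4-[(4R)-4-benzyl-2-oxo-1,3-oxazolidin-3-yl]-4-oxobutanoate, via mixed pivalic anhydride 8 (not isolated)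
Conditions: PivCl, Et3N, THF, −20 °C; then 7, LiCl, −20 °C → rt
Reagents that add atoms: pivaloyl chloride, CC(C)(C)C(Cl)=O (its atoms stay only in 8)
Why: N-acylation of the oxazolidinone through a mixed anhydride (LiCl/Et3N protocol), in which attack occurs at the unhindered succinyl carbonyl and the tert-butyl ester is untouched.

Step 5
Reactants: 9 tert-butyl 4-[(4R)-4-benzyl-2-oxo-1,3-oxazolidin-3-yl]-4-oxobutanoate; 3 4-(benzyloxy)-3,5-dimethoxybenzaldehyde
Product: 11 tert-butyl (3R,4R)-4-Ar-3-{[(4R)-4-benzyl-2-oxo-1,3-oxazolidin-3-yl]carbonyl}-4-hydroxybutanoate, via dibutylboron Z-enolate 10 (not isolated)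
Conditions: Bu2BOTf, iPr2NEt, CH2Cl2, −78 → 0 °C; then 3, −78 → 0 °C; pH 7 buffer, MeOH, 30% H2O2, 0 °C
Reagents that add atoms: dibutylboron triflate, CCCCB(CCCC)OS(=O)(=O)C(F)(F)F (its atoms stay only in 10)
Why: Evans syn-aldol reaction, in which soft enolisation occurs at the more acidic imide α-CH2 and the Z-boron enolate adds to 3 through a Zimmerman–Traxler chair on the face away from the benzyl group of the (R)-auxiliary, setting the two centres (3R,4R) that become C4 and C5 with the aryl group trans to the C9' carbon.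

Step 6
Reactants: 11 aldol adduct; 5 [4-(benzyloxy)-3,5-dimethoxyphenyl]methyl 2,2,2-trichloroacetimidate
Product: 12 tert-butyl (3R,4R)-4-Ar-4-(ArCH2O)-3-{[(4R)-4-benzyl-2-oxo-1,3-oxazolidin-3-yl]carbonyl}butanoate
Conditions: 5 (1.5 equiv), Me3SiOTf (5 mol %), 4 Å MS, CH2Cl2, −40 → 0 °C; Et3N quench
Reagents that add atoms: none
Why: acid-catalysed O-alkylation with a benzylic trichloroacetimidate, in which only the O–H bond of the C5 hydroxyl reacts so that C5 keeps its configuration, while the base-free conditions avoid retro-aldol cleavage and lactonisation onto the ester.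

Step 7
Reactants: 12 arylmethyl ether imide
Product: 13 tert-butyl (3S,4R)-4-Ar-4-(ArCH2O)-3-(hydroxymethyl)butanoate
Conditions: LiBH4, H2O (1 equiv), Et2O–THF, 0 °C
Reagents that add atoms: none
Why: reductive removal of the oxazolidinone auxiliary, since LiBH4 reduces the activated exocyclic imide carbonyl to the primary alcohol C9' much faster than it touches the tert-butyl ester, and 7 is recovered.

Step 8
Reactants: 13 primary alcohol
Product: 14 tert-butyl (3S,4R)-4-Ar-4-(ArCH2O)-3-{[(tert-butyldimethylsilyl)oxy]methyl}butanoate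
Conditions: TBSCl, imidazole, CH2Cl2, 0 °C → rt
Reagents that add atoms: tert-butyldimethylsilyl chloride, CC(C)(C)[Si](C)(C)Cl
Why: silylation of the primary alcohol, which blocks lactonisation onto the ester and leaves neither an O–H bond nor an activated C–H bond on C9' for the enolate and carbene steps.

Step 9
Reactants: 14 silyl ether ester
Product: 17 tert-butyl (3S,4R)-4-Ar-4-(ArCH2O)-3-{[(tert-butyldimethylsilyl)oxy]methyl}-2-diazobutanoate, via lithium ester enolate 15 (not isolated), via trifluoroacetyl ester 16 (not isolated)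
Conditions: LiN(iPr)2, THF, −78 °C; CF3CO2CH2CF3, −78 °C; cold 5% aq HCl; then p-ABSA, Et3N, H2O (1 equiv), MeCN, rt
Reagents that add atoms: 4-acetamidobenzenesulfonyl azide (p-ABSA), CC(=O)Nc1ccc(cc1)S(=O)(=O)N=[N+]=[N-] (the two diazo nitrogens); 2,2,2-trifluoroethyl trifluoroacetate, FC(F)(F)COC(=O)C(F)(F)F (its atoms stay only in 16); lithium diisopropylamide, CC(C)N([Li])C(C)C (lithium only in 15)
Why: detrifluoroacetylative diazo transfer (Claisen acylation, then Regitz-type deacylative transfer), needed because the simple ester is not acidic enough for direct transfer, so the enolate is trifluoroacetylated and the resulting β-keto ester takes N2 from the sulfonyl azide with loss of the trifluoroacetyl group, the enolate having no β leaving group and the C4 and C5 centres not being touched.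

Step 10
Reactants: 17 diazo ester
Product: 18 tert-butyl (2S,3R,4S,5R)-2,5-bis(Ar)-4-{[(tert-butyldimethylsilyl)oxy]methyl}oxolane-3-carboxylate
Conditions: Rh2(PTTL)4 [dirhodium tetrakis(N-phthaloyl-tert-leucinate)] (2 mol %, matched enantiomer), 4 Å MS, toluene, −78 → −40 °C, slow addition of 17
Reagents that add atoms: none
Why: Loss of N2 from 17 at the dirhodium tetracarboxylate should give an electrophilic rhodium carbene at C3, which inserts into the C2–H bond of the benzylic ether in one concerted, three-centre, hydride-transfer-like step, so that the C2–C3 bond and the new C3–H bond form together and the catalyst is released. The closest known reaction type is the dirhodium-carboxylate-catalysed 1,5 C–H insertion of α-diazo esters next to an ether oxygen, which gives cis-2-aryl-3-carboxylate oxacycles with phthalimido-carboxylate catalysts. The oxolane closes as a five-membered ring by 1,5 insertion through a chair-like array of C3, C4, C5, O1, C2 and the migrating hydrogen, and no other ring size competes because only the C2–H bond is activated by both an aryl group and O1. C2 is controlled by the resident C5 centre, since both aryl groups sit pseudo-equatorially in that array and so end up cis across O1, while C3 is controlled by the resident C4 centre (ester anti to the silyloxymethyl arm) together with the chiral carboxylate wall, which is expected to hold the C2 aryl group on the ester side. The step needs chemoselectivity over 1,2-hydride shift from C4–H and over attack on the C5 aryl ring, and it needs the 2,3-cis, 3,4-trans, 2,5-cis arrangement; the bulky carboxylate at low temperature slows the hydride shift, the doubly activated C2–H bond should outrun aromatic substitution, and the trans C4/C5 pair fixed by the aldol biases both new centres. The product is the kinetic C3 epimer and is therefore kept away from base until the ester is reduced.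

Step 11
Reactants: 18 oxolane ester
Product: 19 [(2S,3S,4S,5R)-2,5-bis(Ar)-4-{[(tert-butyldimethylsilyl)oxy]methyl}oxolan-3-yl]methanol
Conditions: LiAlH4, THF, −20 → 0 °C
Reagents that add atoms: none
Why: hydride reduction of the tert-butyl ester to the primary alcohol C9, which at low temperature should be faster than enolisation so that C3 keeps its configuration, the silyl and benzyl ethers being inert.

Step 12
Reactants: 19 mono-silylated diol
Product: 20 [(2S,3S,4S,5R)-2,5-bis(Ar)oxolane-3,4-diyl]dimethanol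
Conditions: Bu4NF, THF, 0 °C → rt
Reagents that add atoms: none
Why: fluoride cleavage of the silyl ether driven by the strong Si–F bond, under conditions that do not ionise the benzylic ring C–O bonds.

Step 13
Reactants: 20 bis(benzyl ether) diol
Product: 21 [(2S,3S,4S,5R)-2,5-bis(4-hydroxy-3,5-dimethoxyphenyl)oxolane-3,4-diyl]dimethanol (target)
Conditions: H2 (1 atm), 10% Pd/C, EtOAc–MeOH, rt, stopped once both benzyl ethers are gone
Reagents that add atoms: none
Why: hydrogenolysis of the two aryl benzyl ethers over Pd/C, which cleave much faster than the benzylic C–O bonds of the oxolane ring under neutral conditions, so no stereocentre is touched.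

**Compound list**

1 | syringaldehyde (4-hydroxy-3,5-dimethoxybenzaldehyde) | COc1cc(C=O)cc(OC)c1O | starting material
2 | benzyl bromide | BrCc1ccccc1 | starting material
3 | 4-(benzyloxy)-3,5-dimethoxybenzaldehyde | COc1cc(C=O)cc(OC)c1OCc1ccccc1 | intermediate
4 | [4-(benzyloxy)-3,5-dimethoxyphenyl]methanol | COc1cc(CO)cc(OC)c1OCc1ccccc1 | intermediate
5 | [4-(benzyloxy)-3,5-dimethoxyphenyl]methyl 2,2,2-trichloroacetimidate | COc1cc(COC(=N)C(Cl)(Cl)Cl)cc(OC)c1OCc1ccccc1 | intermediate
6 | mono-tert-butyl succinate (4-tert-butoxy-4-oxobutanoic acid) | CC(C)(C)OC(=O)CCC(=O)O | starting material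
7 | (R)-4-benzyl-2-oxazolidinone | O=C1N[C@H](Cc2ccccc2)CO1 | starting material
8 | 4-tert-butoxy-4-oxobutanoic pivalic anhydride (formed in the flask) | CC(C)(C)OC(=O)CCC(=O)OC(=O)C(C)(C)C | intermediate
9 | tert-butyl 4-[(4R)-4-benzyl-2-oxo-1,3-oxazolidin-3-yl]-4-oxobutanoate | CC(C)(C)OC(=O)CCC(=O)N1C(=O)OC[C@H]1Cc1ccccc1 | intermediate
10 | dibutylboron Z-enolate of 9 (formed in the flask) | CCCCB(CCCC)O/C(=C\CC(=O)OC(C)(C)C)N1C(=O)OC[C@H]1Cc1ccccc1 | intermediate
11 | tert-butyl (3R,4R)-4-Ar-3-{[(4R)-4-benzyl-2-oxo-1,3-oxazolidin-3-yl]carbonyl}-4-hydroxybutanoate | CC(C)(C)OC(=O)C[C@@H](C(=O)N1C(=O)OC[C@H]1Cc1ccccc1)[C@@H](O)c1cc(OC)c(OCc2ccccc2)c(OC)c1 | intermediate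
12 | tert-butyl (3R,4R)-4-Ar-4-(ArCH2O)-3-{[(4R)-4-benzyl-2-oxo-1,3-oxazolidin-3-yl]carbonyl}butanoate | CC(C)(C)OC(=O)C[C@@H](C(=O)N1C(=O)OC[C@H]1Cc1ccccc1)[C@@H](OCc1cc(OC)c(OCc2ccccc2)c(OC)c1)c1cc(OC)c(OCc2ccccc2)c(OC)c1 | intermediate
13 | tert-butyl (3S,4R)-4-Ar-4-(ArCH2O)-3-(hydroxymethyl)butanoate | CC(C)(C)OC(=O)C[C@@H](CO)[C@@H](OCc1cc(OC)c(OCc2ccccc2)c(OC)c1)c1cc(OC)c(OCc2ccccc2)c(OC)c1 | intermediate
14 | tert-butyl (3S,4R)-4-Ar-4-(ArCH2O)-3-{[(tert-butyldimethylsilyl)oxy]methyl}butanoate | CC(C)(C)OC(=O)C[C@@H](CO[Si](C)(C)C(C)(C)C)[C@@H](OCc1cc(OC)c(OCc2ccccc2)c(OC)c1)c1cc(OC)c(OCc2ccccc2)c(OC)c1 | intermediate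
15 | lithium enolate of ester 14 (formed in the flask) | CC(C)(C)OC(O[Li])=C[C@@H](CO[Si](C)(C)C(C)(C)C)[C@@H](OCc1cc(OC)c(OCc2ccccc2)c(OC)c1)c1cc(OC)c(OCc2ccccc2)c(OC)c1 | intermediate
16 | tert-butyl (3S,4R)-4-Ar-4-(ArCH2O)-3-{[(tert-butyldimethylsilyl)oxy]methyl}-2-(trifluoroacetyl)butanoate, C2 epimers and enol (crude, carried on) | CC(C)(C)OC(=O)C(C(=O)C(F)(F)F)[C@@H](CO[Si](C)(C)C(C)(C)C)[C@@H](OCc1cc(OC)c(OCc2ccccc2)c(OC)c1)c1cc(OC)c(OCc2ccccc2)c(OC)c1 | intermediate
17 | tert-butyl (3S,4R)-4-Ar-4-(ArCH2O)-3-{[(tert-butyldimethylsilyl)oxy]methyl}-2-diazobutanoate | CC(C)(C)OC(=O)C(=[N+]=[N-])[C@@H](CO[Si](C)(C)C(C)(C)C)[C@@H](OCc1cc(OC)c(OCc2ccccc2)c(OC)c1)c1cc(OC)c(OCc2ccccc2)c(OC)c1 | intermediate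
18 | tert-butyl (2S,3R,4S,5R)-2,5-bis(Ar)-4-{[(tert-butyldimethylsilyl)oxy]methyl}oxolane-3-carboxylate | COc1cc([C@H]2O[C@@H](c3cc(OC)c(OCc4ccccc4)c(OC)c3)[C@H](CO[Si](C)(C)C(C)(C)C)[C@H]2C(=O)OC(C)(C)C)cc(OC)c1OCc1ccccc1 | intermediate
19 | [(2S,3S,4S,5R)-2,5-bis(Ar)-4-{[(tert-butyldimethylsilyl)oxy]methyl}oxolan-3-yl]methanol | COc1cc([C@H]2O[C@@H](c3cc(OC)c(OCc4ccccc4)c(OC)c3)[C@H](CO[Si](C)(C)C(C)(C)C)[C@H]2CO)cc(OC)c1OCc1ccccc1 | intermediate
20 | [(2S,3S,4S,5R)-2,5-bis(Ar)oxolane-3,4-diyl]dimethanol | COc1cc([C@H]2O[C@@H](c3cc(OC)c(OCc4ccccc4)c(OC)c3)[C@H](CO)[C@H]2CO)cc(OC)c1OCc1ccccc1 | intermediate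
21 | [(2S,3S,4S,5R)-2,5-bis(4-hydroxy-3,5-dimethoxyphenyl)oxolane-3,4-diyl]dimethanol | COc1cc([C@H]2O[C@@H](c3cc(OC)c(O)c(OC)c3)[C@H](CO)[C@H]2CO)cc(OC)c1O | target

**Step count and risks**

Total steps: 13. Longest linear sequence: 11 steps (1 → 3 → 4 → 5 → 12 → 13 → 14 → 17 → 18 → 19 → 20 → 21).

Steps most likely to fail:

1. Step 10 (carbene insertion). The carbene may undergo 1,2-hydride shift from C4–H to the unsaturated ester or attack the C5 aryl ring faster than it inserts. The insertion may also place the ester trans to the C2 aryl group, or the kinetic cis ester may epimerise at C3.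

2. Step 6 (O-arylmethylation). The acid may ionise the electron-rich C5 carbinol, with loss of configuration at C5 or lactonisation onto the tert-butyl ester. The benzylic cation may also alkylate the dimethoxyaryl rings, or imidate 5 may rearrange to its amide before it transfers the group. The fallback sets out from alcohol 4 and aldol adduct 11 and comes back at ether 12, forming the same C–O bond without acid.
   - 4 is heated with 2-chloropyridine, KOH and 18-crown-6 in toluene to give the 2-(arylmethoxy)pyridine F1.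
   - F1 is mixed with 11 and MgO in PhCF3 and treated with MeOTf at 0 °C, which forms the N-methylpyridinium triflate F2 in the flask.
   - On warming to about 60 °C, F2 should hand its arylmethyl group to the C5 hydroxyl under buffered conditions and give 12.

3. Step 9 (diazo transfer). Trifluoroacetylation of the β-branched enolate may stay incomplete, or the trifluoroacetyl group may be lost before N2 is transferred, so that 14 is returned. The fallback sets out from 14 and comes back at diazo ester 17 through an amine.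
   - KN(SiMe3)2 in THF at −78 °C gives the potassium enolate F3.
   - Azide transfer from 2,4,6-triisopropylbenzenesulfonyl azide followed by an AcOH quench should give the α-azido ester F4; either C2 epimer serves.
   - Staudinger reduction (PPh3, THF–H2O) gives the α-amino ester F5.
   - Diazotisation with isoamyl nitrite and catalytic AcOH in warm CHCl3 should give 17.

**Further compounds**

F1 | step 6 | 2-{[4-(benzyloxy)-3,5-dimethoxyphenyl]methoxy}pyridine | COc1cc(COc2ccccn2)cc(OC)c1OCc1ccccc1
F2 | step 6 | 2-{[4-(benzyloxy)-3,5-dimethoxyphenyl]methoxy}-1-methylpyridin-1-ium triflate | COc1cc(COc2cccc[n+]2C)cc(OC)c1OCc1ccccc1.[O-]S(=O)(=O)C(F)(F)F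
F3 | step 9 | potassium enolate of ester 14 | CC(C)(C)OC(O[K])=C[C@@H](CO[Si](C)(C)C(C)(C)C)[C@@H](OCc1cc(OC)c(OCc2ccccc2)c(OC)c1)c1cc(OC)c(OCc2ccccc2)c(OC)c1
F4 | step 9 | tert-butyl (3S,4R)-2-azido-4-Ar-4-(ArCH2O)-3-{[(tert-butyldimethylsilyl)oxy]methyl}butanoate (C2 epimers) | CC(C)(C)OC(=O)C(N=[N+]=[N-])[C@@H](CO[Si](C)(C)C(C)(C)C)[C@@H](OCc1cc(OC)c(OCc2ccccc2)c(OC)c1)c1cc(OC)c(OCc2ccccc2)c(OC)c1
F5 | step 9 | tert-butyl (3S,4R)-2-amino-4-Ar-4-(ArCH2O)-3-{[(tert-butyldimethylsilyl)oxy]methyl}butanoate (C2 epimers) | CC(C)(C)OC(=O)C(N)[C@@H](CO[Si](C)(C)C(C)(C)C)[C@@H](OCc1cc(OC)c(OCc2ccccc2)c(OC)c1)c1cc(OC)c(OCc2ccccc2)c(OC)c1
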